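The route rests on cutting the bond between furan C2 and C1' of the 3,5-dihydroxyphenyl ring, reading the C2=C3 enol ether of the furan ring as a masked alkyne whose oxygen (O1) is a phenol ortho to it. In one operation, fluoride unmasks a 2-(silylethynyl)phenol that already carries the 3-methyl-2-oxobutyl chain, the methoxy group and a silyl-protected hydroxyl. Sonogashira coupling with 5-iodoresorcinol forms the C2–C1' bond, 5-endo-dig closure builds the furan ring, and the same fluoride frees the C6 hydroxyl, so the step should deliver moracin Q directly. The pentasubstituted alkynylphenol comes from 3-bromo-2-methoxyphenol by steric C–H borylation/oxidation, ketone α-arylation, iodination and alkynylation.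

Key step: step 6

Remark: moracin Q has no stereocentre, stereoaxis or configurable double bond, so the given structure is achiral and the route needs no stereocontrol; the four starting materials are taken to be commercial.

Step 1
Reactants: 1 3-bromo-2-methoxyphenol
Product: 2 (3-bromo-2-methoxyphenoxy)triisopropylsilane
Conditions: TIPSCl, imidazole, DMF, rt
Reagents that add atoms: chlorotriisopropylsilane (TIPSCl) CC(C)[Si](Cl)(C(C)C)C(C)C
Why: Standard silyl ether formation on a phenol, with the bulky triisopropylsilyl group chosen because it shields its ortho C–H in steps 2 and 4, withstands the alkoxide base of step 3 and is removed by the same fluoride that triggers step 6.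

Step 2
Reactants: 2 (3-bromo-2-methoxyphenoxy)triisopropylsilane
Product: 4 3-bromo-4-methoxy-5-(triisopropylsilyloxy)phenol, via aryl pinacol boronate 3 (not isolated)
Conditions: [Ir(OMe)(cod)]2 (1.5 mol %), dtbpy (3 mol %), B2pin2 (1.0 equiv), THF, 80 °C; then NaBO3·4H2O, THF–H2O, rt
Reagents that add atoms: bis(pinacolato)diboron CC1(C)OB(OC1(C)C)B1OC(C)(C)C(C)(C)O1 (boryl group of 3); sodium perborate [Na+].[O-]B1OO1 (phenol oxygen of 4)
Why: Iridium-catalysed aromatic C–H borylation (Hartwig–Miyaura type) is sterically governed and should strike only the C–H flanked by two hydrogens (meta to Br and to OSi, para to OMe) while leaving the C–Br bond intact, after which perborate oxidation converts the C–B bond into the phenol C–O bond at the same carbon.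

Step 3
Reactants: 4 3-bromo-4-methoxy-5-(triisopropylsilyloxy)phenol; 5 3-methylbutan-2-one (3 equiv)
Product: 6 1-[5-hydroxy-2-methoxy-3-(triisopropylsilyloxy)phenyl]-3-methylbutan-2-one
Conditions: Pd2(dba)3 (2 mol %), Xantphos (5 mol %), NaOt-Bu (2.4 equiv), toluene, 80 °C
Reagents that add atoms: none
Why: Palladium-catalysed α-arylation of a ketone enolate (Buchwald–Hartwig type) should occur at the unhindered methyl terminus of the methyl isopropyl ketone and stop at monoarylation because of the ortho-methoxy group and the excess ketone, while the phenol travels as its phenoxide (hence the extra base), meta to bromine and unable to interfere.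

Step 4
Reactants: 6 1-[5-hydroxy-2-methoxy-3-(triisopropylsilyloxy)phenyl]-3-methylbutan-2-one
Product: 7 1-[3-hydroxy-2-iodo-6-methoxy-5-(triisopropylsilyloxy)phenyl]-3-methylbutan-2-one
Conditions: NIS (1.05 equiv), TsOH·H2O (10 mol %), MeCN, 0 °C, dark
Reagents that add atoms: N-iodosuccinimide O=C1CCC(=O)N1I
Why: Electrophilic aromatic iodination ortho to the free hydroxyl (para is blocked by OMe) should choose the ortho carbon that is also para to the silyloxy group and next to the ketone-bearing CH2, because the other ortho C–H lies under the triisopropylsilyl group that the neighbouring methoxy group pushes toward it.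

Step 5
Reactants: 7 1-[3-hydroxy-2-iodo-6-methoxy-5-(triisopropylsilyloxy)phenyl]-3-methylbutan-2-one; 8 ethynyltrimethylsilane (1.5 equiv)
Product: 9 1-[3-hydroxy-6-methoxy-5-(triisopropylsilyloxy)-2-[(trimethylsilyl)ethynyl]phenyl]-3-methylbutan-2-one
Conditions: Pd(PPh3)2Cl2 (3 mol %), CuI (6 mol %), Et3N–THF, 40 °C, Ar
Reagents that add atoms: none
Why: Sonogashira coupling of the aryl iodide with the terminal alkyne runs under mild amine conditions that leave the ketone and silyl ether untouched, and the moderate temperature should keep the ortho-hydroxy alkyne from cyclising prematurely.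

Step 6
Reactants: 9 1-[3-hydroxy-6-methoxy-5-(triisopropylsilyloxy)-2-[(trimethylsilyl)ethynyl]phenyl]-3-methylbutan-2-one; 10 5-iodobenzene-1,3-diol (5-iodoresorcinol)
Product: 13 moracin Q, via free ethynylphenol 11 (not isolated), via diarylalkyne 12 (not isolated)
Conditions: Pd(PPh3)2Cl2 (5 mol %), CuI (10 mol %), TBAF (1 M in THF, 6 equiv), THF, rt → 60 °C, Ar; aq NH4Cl
Reagents that add atoms: none
Why: Fluoride cleaves the C(sp)–SiMe3 bond and the aryl O–Si(i-Pr)3 bond of 9 to give terminal alkyne 11, which enters the Sonogashira cycle as its copper acetylide; oxidative addition of Pd(0) into the C–I bond of 10, transmetalation and reductive elimination join the alkyne terminus (the future furan C2) to C1' of the resorcinol ring in 12. The phenoxide ortho to the alkyne then adds to the Cu/Pd-activated triple bond and protodemetalation gives the aromatic furan, so the two alkyne carbons become C2 and C3 and the phenol oxygen becomes O1. The closest known reaction type is the domino Sonogashira coupling–heteroannulation of o-ethynylphenols with aryl halides, run here in its fluoride-triggered (sila-Sonogashira) form. The furan ring is the only ring closed, by 5-endo-dig attack of oxygen. No stereocentre is formed. The step needs coupling before cyclisation and O-cyclisation by the ortho phenoxide only: an aryl iodide is the most reactive class of coupling partner, the phenol is far more acidic than the benzylic ketone, the para hydroxyl and the resorcinol hydroxyls cannot reach the alkyne, and oxygen is excluded to suppress alkyne dimerisation.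

Compound list
1 | 3-bromo-2-methoxyphenol | COc1c(O)cccc1Br | starting material
2 | (3-bromo-2-methoxyphenoxy)triisopropylsilane | COc1c(O[Si](C(C)C)(C(C)C)C(C)C)cccc1Br | intermediate
3 | 2-[3-bromo-4-methoxy-5-(triisopropylsilyloxy)phenyl]-4,4,5,5-tetramethyl-1,3,2-dioxaborolane (not isolated) | COc1c(O[Si](C(C)C)(C(C)C)C(C)C)cc(B2OC(C)(C)C(C)(C)O2)cc1Br | intermediate
4 | 3-bromo-4-methoxy-5-(triisopropylsilyloxy)phenol | COc1c(O[Si](C(C)C)(C(C)C)C(C)C)cc(O)cc1Br | intermediate
5 | 3-methylbutan-2-one | CC(=O)C(C)C | starting material
6 | 1-[5-hydroxy-2-methoxy-3-(triisopropylsilyloxy)phenyl]-3-methylbutan-2-one | COc1c(O[Si](C(C)C)(C(C)C)C(C)C)cc(O)cc1CC(=O)C(C)C | intermediate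
7 | 1-[3-hydroxy-2-iodo-6-methoxy-5-(triisopropylsilyloxy)phenyl]-3-methylbutan-2-one | COc1c(O[Si](C(C)C)(C(C)C)C(C)C)cc(O)c(I)c1CC(=O)C(C)C | intermediate
8 | ethynyltrimethylsilane | C#C[Si](C)(C)C | starting material
9 | 1-[3-hydroxy-6-methoxy-5-(triisopropylsilyloxy)-2-[(trimethylsilyl)ethynyl]phenyl]-3-methylbutan-2-one | COc1c(O[Si](C(C)C)(C(C)C)C(C)C)cc(O)c(C#C[Si](C)(C)C)c1CC(=O)C(C)C | intermediate
10 | 5-iodobenzene-1,3-diol (5-iodoresorcinol) | Oc1cc(O)cc(I)c1 | starting material
11 | 1-(2-ethynyl-3,5-dihydroxy-6-methoxyphenyl)-3-methylbutan-2-one (not isolated) | COc1c(O)cc(O)c(C#C)c1CC(=O)C(C)C | intermediate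
12 | 1-[2-[(3,5-dihydroxyphenyl)ethynyl]-3,5-dihydroxy-6-methoxyphenyl]-3-methylbutan-2-one (not isolated) | COc1c(O)cc(O)c(C#Cc2cc(O)cc(O)c2)c1CC(=O)C(C)C | intermediate
13 | moracin Q, 1-[2-(3,5-dihydroxyphenyl)-6-hydroxy-5-methoxy-1-benzofuran-4-yl]-3-methylbutan-2-one | COc1c(O)cc2oc(-c3cc(O)cc(O)c3)cc2c1CC(=O)C(C)C | target

Total step count: 6
Longest linear sequence: 6 steps (1 → 2 → 4 → 6 → 7 → 9 → 13); 5, 8 and 10 enter as purchased partners.

Steps most likely to fail

Step 6 (key step). Process at risk: once fluoride has unmasked the ethynylphenoxide, its own 5-endo cyclisation or oxidative alkyne dimerisation may outrun capture by the arylpalladium species, and the several phenoxides present may slow oxidative addition or be degraded. The fallback closes the ring first and then makes the same C2–C1' bond by boron cross-coupling. Setting out from 9, TBAF in THF without catalyst or coupling partner should deliberately drive desilylation and cyclisation to 1-(6-hydroxy-5-methoxy-1-benzofuran-4-yl)-3-methylbutan-2-one F1. Iridium-catalysed C–H borylation of F1 (excess B2pin2, [Ir(OMe)(cod)]2/dtbpy, THF, 60 °C) should pass through the O,C2-diborylated species 1-[5-methoxy-2-(pinacolboryl)-6-(pinacolboryloxy)-1-benzofuran-4-yl]-3-methylbutan-2-one F2 (not isolated; the phenol is masked in the flask as its boryl ether and released on aqueous work-up). This should give the furan C2 boronate 1-[6-hydroxy-5-methoxy-2-(4,4,5,5-tetramethyl-1,3,2-dioxaborolan-2-yl)-1-benzofuran-4-yl]-3-methylbutan-2-one F3, since furan C2–H is the most reactive and least hindered C–H. Suzuki–Miyaura coupling of F3 with 10 (Pd(dppf)Cl2, K3PO4, dioxane–H2O, 60 °C), which tolerates free phenols, then comes back to the route at 13.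

Step 3. Process at risk: sluggish oxidative addition of the bromophenoxide, over-arylation of the product enolate, or loss of the silyl ether to the excess alkoxide. The fallback replaces enolate coupling by polar C–C bond formation and moves the hydroxylation after it. Setting out from 2, bromine–lithium exchange (n-BuLi, THF, −78 °C) gives [2-methoxy-3-(triisopropylsilyloxy)phenyl]lithium F4. Its BF3·OEt2-assisted opening of 2-isopropyloxirane (CC(C)C1CO1) at the terminal carbon should give racemic 1-[2-methoxy-3-(triisopropylsilyloxy)phenyl]-3-methylbutan-2-ol F5. Dess–Martin oxidation erases the carbinol centre and gives 1-[2-methoxy-3-(triisopropylsilyloxy)phenyl]-3-methylbutan-2-one F6. The C–H borylation/perborate oxidation of step 2, again confined to the one C–H flanked by two hydrogens, should pass through 1-[2-methoxy-5-(4,4,5,5-tetramethyl-1,3,2-dioxaborolan-2-yl)-3-(triisopropylsilyloxy)phenyl]-3-methylbutan-2-one F7 (not isolated) and comes back to the route at 6.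

Step 4. Process at risk: iodination at the other ortho position, or oxidation of the 4-methoxyphenol unit to a quinone by the iodonium source. The fallback delivers a carbon electrophile through a magnesium phenoxide and then homologates by one carbon, bypassing steps 4 and 5. Setting out from 6, Casnati–Skattebøl ortho-formylation (MgCl2, Et3N, paraformaldehyde, MeCN, reflux) should give 2-hydroxy-5-methoxy-6-(3-methyl-2-oxobutyl)-4-(triisopropylsilyloxy)benzaldehyde F8. Its chelated transition state is non-oxidising, ortho-specific and more sensitive to the silyl shielding than a free iodonium source. Seyferth–Gilbert homologation with the Ohira–Bestmann reagent (K2CO3, MeOH, rt) should give the terminal alkyne 1-[2-ethynyl-3-hydroxy-6-methoxy-5-(triisopropylsilyloxy)phenyl]-3-methylbutan-2-one F9. F9 enters step 6 in place of 9 and comes back to the route at 11 once fluoride has removed its silyl ether.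

Further compounds
F1 | step 6 | 1-(6-hydroxy-5-methoxy-1-benzofuran-4-yl)-3-methylbutan-2-one | COc1c(O)cc2occc2c1CC(=O)C(C)C
F2 | step 6 | 1-[5-methoxy-2-(pinacolboryl)-6-(pinacolboryloxy)-1-benzofuran-4-yl]-3-methylbutan-2-one (not isolated) | COc1c(OB3OC(C)(C)C(C)(C)O3)cc2oc(B4OC(C)(C)C(C)(C)O4)cc2c1CC(=O)C(C)C
F3 | step 6 | 1-[6-hydroxy-5-methoxy-2-(4,4,5,5-tetramethyl-1,3,2-dioxaborolan-2-yl)-1-benzofuran-4-yl]-3-methylbutan-2-one | COc1c(O)cc2oc(B3OC(C)(C)C(C)(C)O3)cc2c1CC(=O)C(C)C
F4 | step 3 | [2-methoxy-3-(triisopropylsilyloxy)phenyl]lithium (not isolated) | [Li]c1cccc(O[Si](C(C)C)(C(C)C)C(C)C)c1OC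
F5 | step 3 | 1-[2-methoxy-3-(triisopropylsilyloxy)phenyl]-3-methylbutan-2-ol (racemic) | COc1c(O[Si](C(C)C)(C(C)C)C(C)C)cccc1CC(O)C(C)C
F6 | step 3 | 1-[2-methoxy-3-(triisopropylsilyloxy)phenyl]-3-methylbutan-2-one | COc1c(O[Si](C(C)C)(C(C)C)C(C)C)cccc1CC(=O)C(C)C
F7 | step 3 | 1-[2-methoxy-5-(4,4,5,5-tetramethyl-1,3,2-dioxaborolan-2-yl)-3-(triisopropylsilyloxy)phenyl]-3-methylbutan-2-one (not isolated) | COc1c(O[Si](C(C)C)(C(C)C)C(C)C)cc(B2OC(C)(C)C(C)(C)O2)cc1CC(=O)C(C)C
F8 | step 4 | 2-hydroxy-5-methoxy-6-(3-methyl-2-oxobutyl)-4-(triisopropylsilyloxy)benzaldehyde | COc1c(O[Si](C(C)C)(C(C)C)C(C)C)cc(O)c(C=O)c1CC(=O)C(C)C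
F9 | step 4 | 1-[2-ethynyl-3-hydroxy-6-methoxy-5-(triisopropylsilyloxy)phenyl]-3-methylbutan-2-one | COc1c(O[Si](C(C)C)(C(C)C)C(C)C)cc(O)c(C#C)c1CC(=O)C(C)C
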